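**Plan**

- The target is read as fisetinidol-(4α→8)-afzelechin (upper unit 2R,3S,4S, 2,3-trans-3,4-trans; lower unit 2R,3S). Retrosynthesis first strips it to an octa-O-benzyl 5-chloro derivative, then cuts ring C of the upper unit at O1–C8a and C4–C4a, so that ring A of the upper unit leaves as an aryne and a 2,4-diaryl-3-(benzyloxy)oxetane remains, in which O1–C4 is a temporary ring bond.
- The feature that allows this: C4 is benzylic to C8 of ring A of the afzelechin unit, which carries O1 and O7 ortho and O5 para to C8. A C4–O bond therefore ionizes once its oxygen is arylated. O1 and C4 are 1,3-related through C2–C3, so the four-membered ring maps onto ring C after insertion of the two aryne carbons (C8a, C4a).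
- The oxetane is cut at O1–C2 (closure of a 1,3-diol), the diol at C4–C8 of the afzelechin unit (aryllithium plus Weinreb amide), and the amide at C2–C3 (glycolate aldol).
- Forward: afzelechin supplies the lower unit with its rings intact; the C2–C3–C4 chain is joined to its C8; the oxetane is closed; ring C of the upper unit is formed and ring A attached in one operation; hydrogenolysis removes eight benzyl groups and the chlorine.
- Stereochemistry: the lower unit is bought; C3 and C2 of the upper unit come from an Evans syn glycolate aldol (C2 is inverted in the oxetane closure, giving 2,3-trans); C4 is set in the key step by substrate control, whatever the C4 configuration of the oxetane.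

Key step: step 13

Remark: (+)-afzelechin is taken as a purchasable chiral-pool flavan-3-ol; in acyclic precursors the labels O1, C2, C3 and C4 mean the positions these atoms take in ring C of the upper unit.

**Route**

Step 1
Reactants: 1 (+)-afzelechin
Product: 2 5,7,4'-tri-O-benzylafzelechin
Conditions: BnBr (3.3 equiv), K2CO3, DMF, 0 °C to rt
Reagents that add atoms: benzyl bromide, BrCc1ccccc1
Why: Williamson O-alkylation in which carbonate deprotonates only the three phenols and leaves the secondary 3-OH and both stereocenters untouched.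

Step 2
Reactants: 2 5,7,4'-tri-O-benzylafzelechin
Product: 3 3,5,7,4'-tetra-O-benzylafzelechin
Conditions: NaH, BnBr, Bu4NI (cat.), DMF, 0 °C to rt
Reagents that add atoms: benzyl bromide, BrCc1ccccc1
Why: Williamson etherification of the secondary alkoxide, which blocks the 3-OH against the organolithium of step 7 and the aryne of step 13.

Step 3
Reactants: 3 3,5,7,4'-tetra-O-benzylafzelechin
Product: 4 8-bromo-3,5,7,4'-tetra-O-benzylafzelechin
Conditions: NBS (1.0 equiv), CH2Cl2, −78 to −20 °C
Reagents that add atoms: N-bromosuccinimide, O=C1CCC(=O)N1Br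
Why: electrophilic aromatic bromination, expected at C8 because this position, flanked by O1 and the 7-benzyloxy group, is the most nucleophilic site of the phloroglucinol-type ring A, as is usual for 5,7-di-O-benzyl flavan-3-ol ethers.

Step 4
Reactants: 5 (R)-4-benzyloxazolidin-2-one; 6 2-(benzyloxy)acetyl chloride
Product: 8 (R)-4-benzyl-3-[2-(benzyloxy)acetyl]oxazolidin-2-one, via N-lithio oxazolidinone 7 (not isolated)
Conditions: n-BuLi, THF, −78 °C; then 6, −78 to 0 °C
Reagents that add atoms: none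
Why: N-acylation of the lithiated oxazolidinone by the acid chloride, the standard entry to glycolate imides.

Step 5
Reactants: 8 (R)-4-benzyl-3-[2-(benzyloxy)acetyl]oxazolidin-2-one; 9 3,4-bis(benzyloxy)benzaldehyde
Product: 12 (2R,3S)-syn-aldol imide, via boron enolate 10 (not isolated), via boron aldolate 11 (not isolated)
Conditions: Bu2BOTf, Et3N, CH2Cl2, −78 to 0 °C; 9, −78 to 0 °C; pH 7 buffer, MeOH, H2O2, 0 °C
Reagents that add atoms: none
Why: Evans syn aldol in which the Z-boron enolate reacts through a closed Zimmerman–Traxler chair with one face shielded by the benzyl group of the (R)-auxiliary, which should set the (2R,3S) syn pair: the benzyloxy carbon becomes C3 of the upper unit unchanged and the carbinol carbon becomes C2 after the inversion of step 9.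

Step 6
Reactants: 12 (2R,3S)-syn-aldol imide
Product: 13 (2R,3S)-2-(benzyloxy)-3-[3,4-bis(benzyloxy)phenyl]-3-hydroxy-N-methoxy-N-methylpropanamide
Conditions: AlMe3, MeNH(OMe)·HCl, CH2Cl2, −10 to 0 °C; aqueous Rochelle salt
Reagents that add atoms: N,O-dimethylhydroxylamine hydrochloride, CNOC.Cl
Why: aluminium amide transamidation (Weinreb amide formation), assisted by the free β-hydroxyl, which releases the auxiliary without touching either stereocenter.

Step 7
Reactants: 4 8-bromo-3,5,7,4'-tetra-O-benzylafzelechin; 13 Weinreb amide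
Product: 17 (2R,3S)-β-hydroxy ketone, via aryllithium 14 (not isolated), via chloromagnesium alkoxide 15 (not isolated), via tetrahedral adduct 16 (not isolated)
Conditions: 4, n-BuLi, THF, −78 °C; separately 13, i-PrMgCl (1.0 equiv), THF, −40 °C; combine at −78 °C, then to −30 °C; sat. aq. NH4Cl
Reagents that add atoms: none
Why: bromine–lithium exchange followed by Weinreb ketone synthesis, in which the chelated tetrahedral adduct stops over-addition and the magnesium alkoxide protects the hydroxyl in the flask without risk of retro-aldol cleavage; no stereocenter is formed.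

Step 8
Reactants: 17 (2R,3S)-β-hydroxy ketone
Product: 19 (1S,2R,3R)-syn-1,3-diol, via boron chelate 18 (not isolated)
Conditions: Et2BOMe, THF/MeOH (4:1), −78 °C; NaBH4, −78 to −40 °C; repeated evaporation from MeOH (no acid)
Reagents that add atoms: none
Why: Narasaka–Prasad reduction, in which external hydride attacks the six-membered boron chelate to give the 1,3-syn diol; this carbinol center is erased again in step 13, so a single isomer is wanted only for clean handling.

Step 9
Reactants: 19 (1S,2R,3R)-syn-1,3-diol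
Product: 21 (2R,3R,4R)-3-(benzyloxy)-2-[3,4-bis(benzyloxy)phenyl]-4-(tetra-O-benzylafzelechin-8-yl)oxetane, via monotosylate 20 (not isolated)
Conditions: KOt-Bu (1.05 equiv), THF, −40 °C; TsCl (1.0 equiv); KOt-Bu (1.2 equiv), −40 to 0 °C; chromatography on Et3N-deactivated silica
Reagents that add atoms: none
Why: one-pot sulfonylation and Williamson closure (4-exo-tet), in which the less hindered hydroxyl on the ring B side should be sulfonylated and then displaced by the alkoxide next to the di-ortho-substituted aryl group with inversion at C2, placing the ring B aryl group trans to the 3-benzyloxy group.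

Step 10
Reactants: 22 4-(benzyloxy)phenol
Product: 23 4-(benzyloxy)-2-chlorophenol
Conditions: SO2Cl2 (1.0 equiv), i-Bu2NH (cat.), toluene, 0 °C to rt
Reagents that add atoms: sulfuryl chloride, O=S(=O)(Cl)Cl
Why: amine-catalysed ortho-chlorination of a para-blocked phenol, the free hydroxyl directing more strongly than the benzyloxy group.

Step 11
Reactants: 23 4-(benzyloxy)-2-chlorophenol
Product: 24 4-(benzyloxy)-2-bromo-6-chlorophenol
Conditions: NBS (1.0 equiv), i-Pr2NH (cat.), CH2Cl2, 0 °C
Reagents that add atoms: N-bromosuccinimide, O=C1CCC(=O)N1Br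
Why: electrophilic bromination at the only free position ortho to the hydroxyl.

Step 12
Reactants: 24 4-(benzyloxy)-2-bromo-6-chlorophenol
Product: 27 4-(benzyloxy)-2-chloro-6-(trimethylsilyl)phenyl trifluoromethanesulfonate, via silyl ether 25 (not isolated), via lithium phenoxide 26 (not isolated)
Conditions: HMDS, THF, 65 °C; evaporate; n-BuLi, THF, −78 °C; Tf2O, −78 °C to rt
Reagents that add atoms: hexamethyldisilazane, C[Si](C)(C)N[Si](C)(C)C; trifluoromethanesulfonic anhydride, O=S(=O)(OS(=O)(=O)C(F)(F)F)C(F)(F)F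
Why: O-silylation, bromine–lithium exchange with retro-Brook O-to-C silyl shift and triflation, the standard one-pot route to Kobayashi-type aryne precursors; exchange at bromine is much faster than at chlorine and the lithiated carbon is meta to chlorine.

Step 13
Reactants: 21 oxetane; 27 4-(benzyloxy)-2-chloro-6-(trimethylsilyl)phenyl trifluoromethanesulfonate
Product: 31 octa-O-benzyl-5-chlorofisetinidol-(4α→8)-afzelechin, via aryne 28 (not isolated), via oxetanium zwitterion 29 (not isolated), via benzylic cation zwitterion 30 (not isolated)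
Conditions: CsF, 18-crown-6, toluene/DME (1:1), 4 Å MS, rt to 40 °C, 27 (2.5 equiv) added slowly
Reagents that add atoms: none
Why: Proposed new method: fluoride unmasks aryne 28, the oxetane oxygen attacks its carbon remote from chlorine (future C8a) so that the aryl anion develops next to the inductively stabilizing chlorine (future C4a), the O-aryloxetanium 29 ionizes at C4–O with release of about 25 kcal/mol of ring strain to a cation stabilized by O1, O5 and O7 of the afzelechin ring A, and zwitterion 30 collapses by C4a–C4 bond formation. The closest known reaction types are the insertion of arynes into the benzylic C–O bond of aryl epoxides to give 2,3-dihydrobenzofurans and the aryne-triggered ring opening of cyclic ethers; ring expansion of a 2-aryloxetane to a chroman is not established. The one ring closed is the pyran ring C of the upper unit, by anion–cation recombination through a six-membered chair-like transition state, formally 6-exo-trig at the cationic C4. C2 and C3 pass unchanged from the oxetane, and the new C4 center is set by substrate control: the planar cation should adopt the A1,3-minimized rotamer with H3 in the plane of the di-ortho-substituted aryl ring, the tethered aryl anion then attacks anti to the 3-benzyloxy group and the C4 aryl group ends up equatorial and trans to O3 (4α; labelled 4R here only because chlorine changes the CIP priorities). The step needs O-arylation at the correct aryne carbon (secured by the 5-chloro substituent, which should override the weak opposite bias of the 7-benzyloxy group), cleavage of C4–O and not C2–O (secured by the far better cation stabilization of the trioxygenated ring over the catechol-type ring B), and closure faster than fluoride capture or proton loss (favoured by low fluoride concentration in an aprotic, weakly polar medium).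

Step 14
Reactants: 31 octa-O-benzyl-5-chlorofisetinidol-(4α→8)-afzelechin
Product: 32 fisetinidol-(4α→8)-afzelechin (target)
Conditions: H2 (1 atm), Pd(OH)2/C, NaHCO3 (2 equiv), THF/MeOH/H2O (10:10:1), rt; Sephadex LH-20
Reagents that add atoms: none
Why: hydrogenolysis of the eight benzyl ethers together with bicarbonate-buffered hydrodechlorination over palladium, which touches no stereocenter; the interflavan bond of a 5-deoxy upper unit is comparatively resistant to acid.

**Compound list**

1 | (+)-afzelechin, (2R,3S)-2-(4-hydroxyphenyl)chromane-3,5,7-triol | Oc1ccc(cc1)[C@H]1Oc2cc(O)cc(O)c2C[C@@H]1O | starting material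
2 | 5,7,4'-tri-O-benzylafzelechin | C(c1ccccc1)Oc1ccc(cc1)[C@H]1Oc2cc(OCc3ccccc3)cc(OCc3ccccc3)c2C[C@@H]1O | intermediate
3 | 3,5,7,4'-tetra-O-benzylafzelechin | C(c1ccccc1)Oc1ccc(cc1)[C@H]1Oc2cc(OCc3ccccc3)cc(OCc3ccccc3)c2C[C@@H]1OCc1ccccc1 | intermediate
4 | 8-bromo-3,5,7,4'-tetra-O-benzylafzelechin | Brc1c(OCc2ccccc2)cc(OCc2ccccc2)c2C[C@H](OCc3ccccc3)[C@@H](c3ccc(OCc4ccccc4)cc3)Oc12 | intermediate
5 | (R)-4-benzyloxazolidin-2-one | O=C1N[C@H](Cc2ccccc2)CO1 | starting material
6 | 2-(benzyloxy)acetyl chloride | O=C(Cl)COCc1ccccc1 | starting material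
7 | N-lithio-(R)-4-benzyloxazolidin-2-one | [Li]N1[C@H](Cc2ccccc2)COC1=O | intermediate (not isolated)
8 | (R)-4-benzyl-3-[2-(benzyloxy)acetyl]oxazolidin-2-one | O=C(COCc1ccccc1)N1[C@H](Cc2ccccc2)COC1=O | intermediate
9 | 3,4-bis(benzyloxy)benzaldehyde | O=Cc1ccc(OCc2ccccc2)c(OCc2ccccc2)c1 | starting material
10 | (Z)-dibutylboron enolate of 8 | CCCCB(CCCC)O/C(=C\OCc1ccccc1)N1[C@H](Cc2ccccc2)COC1=O | intermediate (not isolated)
11 | dibutylboron aldolate of 12 | CCCCB(CCCC)O[C@@H](c1ccc(OCc2ccccc2)c(OCc2ccccc2)c1)[C@@H](OCc1ccccc1)C(=O)N1[C@H](Cc2ccccc2)COC1=O | intermediate (not isolated)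
12 | (R)-4-benzyl-3-[(2R,3S)-2-(benzyloxy)-3-[3,4-bis(benzyloxy)phenyl]-3-hydroxypropanoyl]oxazolidin-2-one (syn aldol) | O[C@@H](c1ccc(OCc2ccccc2)c(OCc2ccccc2)c1)[C@@H](OCc1ccccc1)C(=O)N1[C@H](Cc2ccccc2)COC1=O | intermediate
13 | (2R,3S)-2-(benzyloxy)-3-[3,4-bis(benzyloxy)phenyl]-3-hydroxy-N-methoxy-N-methylpropanamide | O[C@@H](c1ccc(OCc2ccccc2)c(OCc2ccccc2)c1)[C@@H](OCc1ccccc1)C(=O)N(C)OC | intermediate
14 | 8-lithio-3,5,7,4'-tetra-O-benzylafzelechin | [Li]c1c(OCc2ccccc2)cc(OCc2ccccc2)c2C[C@H](OCc3ccccc3)[C@@H](c3ccc(OCc4ccccc4)cc3)Oc12 | intermediate (not isolated)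
15 | chloromagnesium alkoxide of 13 | Cl[Mg]O[C@@H](c1ccc(OCc2ccccc2)c(OCc2ccccc2)c1)[C@@H](OCc1ccccc1)C(=O)N(C)OC | intermediate (not isolated)
16 | tetrahedral adduct of 14 and 15 (O-lithio N-methoxy-N-methyl hemiaminal; new carbon of undefined configuration) | Cl[Mg]O[C@@H](c1ccc(OCc2ccccc2)c(OCc2ccccc2)c1)[C@@H](OCc1ccccc1)C(O[Li])(N(C)OC)c1c(OCc2ccccc2)cc(OCc2ccccc2)c2C[C@H](OCc3ccccc3)[C@@H](c3ccc(OCc4ccccc4)cc3)Oc12 | intermediate (not isolated)
17 | (2R,3S)-2-(benzyloxy)-3-[3,4-bis(benzyloxy)phenyl]-3-hydroxy-1-(tetra-O-benzylafzelechin-8-yl)propan-1-one | O[C@@H](c1ccc(OCc2ccccc2)c(OCc2ccccc2)c1)[C@@H](OCc1ccccc1)C(=O)c1c(OCc2ccccc2)cc(OCc2ccccc2)c2C[C@H](OCc3ccccc3)[C@@H](c3ccc(OCc4ccccc4)cc3)Oc12 | intermediate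
18 | O-diethylboryl chelate of 17 | CCB(CC)O[C@@H](c1ccc(OCc2ccccc2)c(OCc2ccccc2)c1)[C@@H](OCc1ccccc1)C(=O)c1c(OCc2ccccc2)cc(OCc2ccccc2)c2C[C@H](OCc3ccccc3)[C@@H](c3ccc(OCc4ccccc4)cc3)Oc12 | intermediate (not isolated)
19 | (1S,2R,3R)-2-(benzyloxy)-1-[3,4-bis(benzyloxy)phenyl]-3-(tetra-O-benzylafzelechin-8-yl)propane-1,3-diol (1,3-syn) | O[C@@H](c1ccc(OCc2ccccc2)c(OCc2ccccc2)c1)[C@@H](OCc1ccccc1)[C@H](O)c1c(OCc2ccccc2)cc(OCc2ccccc2)c2C[C@H](OCc3ccccc3)[C@@H](c3ccc(OCc4ccccc4)cc3)Oc12 | intermediate
20 | 1-O-tosylate of 19 (on the carbinol next to ring B) | Cc1ccc(cc1)S(=O)(=O)O[C@@H](c1ccc(OCc2ccccc2)c(OCc2ccccc2)c1)[C@@H](OCc1ccccc1)[C@H](O)c1c(OCc2ccccc2)cc(OCc2ccccc2)c2C[C@H](OCc3ccccc3)[C@@H](c3ccc(OCc4ccccc4)cc3)Oc12 | intermediate (not isolated)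
21 | (2R,3R,4R)-3-(benzyloxy)-2-[3,4-bis(benzyloxy)phenyl]-4-(tetra-O-benzylafzelechin-8-yl)oxetane (2,3-trans, 3,4-cis) | O1[C@H](c2ccc(OCc3ccccc3)c(OCc3ccccc3)c2)[C@@H](OCc2ccccc2)[C@H]1c1c(OCc2ccccc2)cc(OCc2ccccc2)c2C[C@H](OCc3ccccc3)[C@@H](c3ccc(OCc4ccccc4)cc3)Oc12 | intermediate
22 | 4-(benzyloxy)phenol | Oc1ccc(OCc2ccccc2)cc1 | starting material
23 | 4-(benzyloxy)-2-chlorophenol | Oc1ccc(OCc2ccccc2)cc1Cl | intermediate
24 | 4-(benzyloxy)-2-bromo-6-chlorophenol | Oc1c(Br)cc(OCc2ccccc2)cc1Cl | intermediate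
25 | [4-(benzyloxy)-2-bromo-6-chlorophenoxy]trimethylsilane | C[Si](C)(C)Oc1c(Br)cc(OCc2ccccc2)cc1Cl | intermediate (not isolated)
26 | lithium 4-(benzyloxy)-2-chloro-6-(trimethylsilyl)phenoxide | [Li]Oc1c([Si](C)(C)C)cc(OCc2ccccc2)cc1Cl | intermediate (not isolated)
27 | 4-(benzyloxy)-2-chloro-6-(trimethylsilyl)phenyl trifluoromethanesulfonate | C[Si](C)(C)c1cc(OCc2ccccc2)cc(Cl)c1OS(=O)(=O)C(F)(F)F | intermediate
28 | 5-(benzyloxy)-3-chlorobenzyne | ClC1=CC(OCc2ccccc2)=CC#C1 | intermediate (not isolated)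
29 | O-aryloxetanium zwitterion (oxetane oxygen bonded to future C8a, aryl anion at future C4a) | [O+]1(C2=CC(OCc3ccccc3)=CC(Cl)=[C-]2)[C@H](c2ccc(OCc3ccccc3)c(OCc3ccccc3)c2)[C@@H](OCc2ccccc2)[C@H]1c1c(OCc2ccccc2)cc(OCc2ccccc2)c2C[C@H](OCc3ccccc3)[C@@H](c3ccc(OCc4ccccc4)cc3)Oc12 | intermediate (not isolated)
30 | ring-opened zwitterion (aryl ether at O1, aryl anion at C4a, benzylic cation at C4) | [C-]1=C(Cl)C=C(OCc2ccccc2)C=C1O[C@H](c1ccc(OCc2ccccc2)c(OCc2ccccc2)c1)[C@@H](OCc1ccccc1)[CH+]c1c(OCc2ccccc2)cc(OCc2ccccc2)c2C[C@H](OCc3ccccc3)[C@@H](c3ccc(OCc4ccccc4)cc3)Oc12 | intermediate (not isolated)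
31 | (2R,3S,4R)-3,7-bis(benzyloxy)-2-[3,4-bis(benzyloxy)phenyl]-5-chloro-4-(tetra-O-benzylafzelechin-8-yl)chromane (2,3-trans-3,4-trans) | Clc1cc(OCc3ccccc3)cc2O[C@H](c3ccc(OCc4ccccc4)c(OCc4ccccc4)c3)[C@@H](OCc3ccccc3)[C@H](c3c(OCc4ccccc4)cc(OCc4ccccc4)c4C[C@H](OCc5ccccc5)[C@@H](c5ccc(OCc6ccccc6)cc5)Oc34)c12 | intermediate
32 | fisetinidol-(4α→8)-afzelechin, (2R,3S,4S)-2-(3,4-dihydroxyphenyl)-4-[(2R,3S)-3,5,7-trihydroxy-2-(4-hydroxyphenyl)chroman-8-yl]chromane-3,7-diol | Oc1ccc([C@H]2Oc3c(c(O)cc(O)c3[C@@H]3c4ccc(O)cc4O[C@H](c4ccc(O)c(O)c4)[C@H]3O)C[C@@H]2O)cc1 | target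

**Step count and risks**

Total: 14 steps. Longest linear sequence: 8 steps (1, 2, 3, 7, 8, 9, 13, 14; the branch 4, 5, 6, 7, 8, 9, 13, 14 is equally long).

Steps most likely to fail:

1. Step 13. The hindered oxetane oxygen may intercept the aryne too slowly, the ring-opened benzylic cation may be captured by fluoride or lose a proton before it closes, or the oxetanium may open toward ring B. The fallback is the established Lewis-acid interflavan coupling; it sets out from 3 and comes back at 32. Purchased (+)-fustin F1 is benzylated on its three phenols (BnBr, K2CO3, DMF) to 7,3',4'-tri-O-benzylfustin F2 and reduced (NaBH4, THF/MeOH) to the 2,3-trans-3,4-trans flavan-3,4-diol F3. F3 is ionized at C4 with BF3·OEt2 in CH2Cl2 at low temperature in the presence of an excess of 3, and Friedel–Crafts attack by C8 of 3 anti to O3 should give the hepta-O-benzyl dimer F4, to be separated from any 4→6 isomer. Hydrogenolysis of F4 (H2, Pd(OH)2/C) gives 32.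

2. Step 9. Sulfonylation may occur on the wrong hydroxyl, the p-alkoxybenzylic sulfonate may ionize with loss of the C2 configuration, or the γ-sulfonyloxy alkoxide may undergo Grob-type fragmentation in place of 4-exo closure. The fallback fixes the site of activation before the second hydroxyl exists; it sets out from 17 and comes back at 21. Ketone 17 is mesylated on its only hydroxyl (Ms2O, 2,6-lutidine, CH2Cl2, −40 °C) to the β-mesyloxy ketone F5. Reduction with LiBH4 in THF at −78 °C gives the γ-mesyloxy alkoxide of F6, whose less ionic lithium alkoxide should close on warming with inversion at C2 to 21 together with its C4 epimer F7. F7 serves equally, because step 13 erases C4.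

3. Step 7. Acylation of the di-ortho-substituted aryllithium by the amide may be slow, and enolization of the α-benzyloxy amide or metalation of neighbouring benzyl ethers may take over on warming. The fallback uses the more electrophilic aldehyde and restores the ketone by oxidation; it sets out from 13 and comes back at 17. Amide 13 is silylated (TESCl, imidazole) to the TES ether F8 and reduced with i-Bu2AlH at −78 °C to the aldehyde F9. Addition of aryllithium 14 at −78 °C gives the carbinol F10 as a mixture of epimers, buffered Dess–Martin oxidation gives the TES-protected ketone F11, and HF·pyridine in pyridine/THF gives 17.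

**Further compounds**

F1 | step 13 | (+)-fustin, (2R,3R)-3,7,3',4'-tetrahydroxyflavanone (purchased) | O=C1c2ccc(O)cc2O[C@H](c2ccc(O)c(O)c2)[C@H]1O
F2 | step 13 | 7,3',4'-tri-O-benzylfustin | O=C1c2ccc(OCc3ccccc3)cc2O[C@H](c2ccc(OCc3ccccc3)c(OCc3ccccc3)c2)[C@H]1O
F3 | step 13 | (2R,3S,4R)-7-(benzyloxy)-2-[3,4-bis(benzyloxy)phenyl]chromane-3,4-diol | O[C@@H]1c2ccc(OCc3ccccc3)cc2O[C@H](c2ccc(OCc3ccccc3)c(OCc3ccccc3)c2)[C@H]1O
F4 | step 13 | 7,3',4'-tri-O-benzylfisetinidol-(4α→8)-3,5,7,4'-tetra-O-benzylafzelechin (free 3-OH in the upper unit) | c1cc(OCc3ccccc3)cc2O[C@H](c3ccc(OCc4ccccc4)c(OCc4ccccc4)c3)[C@@H](O)[C@H](c3c(OCc4ccccc4)cc(OCc4ccccc4)c4C[C@H](OCc5ccccc5)[C@@H](c5ccc(OCc6ccccc6)cc5)Oc34)c12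
F5 | step 9 | 3-O-mesylate of 17 | CS(=O)(=O)O[C@@H](c1ccc(OCc2ccccc2)c(OCc2ccccc2)c1)[C@@H](OCc1ccccc1)C(=O)c1c(OCc2ccccc2)cc(OCc2ccccc2)c2C[C@H](OCc3ccccc3)[C@@H](c3ccc(OCc4ccccc4)cc3)Oc12
F6 | step 9 | γ-mesyloxy alcohol from F5 (both epimers at the new carbinol carbon) | CS(=O)(=O)O[C@@H](c1ccc(OCc2ccccc2)c(OCc2ccccc2)c1)[C@@H](OCc1ccccc1)C(O)c1c(OCc2ccccc2)cc(OCc2ccccc2)c2C[C@H](OCc3ccccc3)[C@@H](c3ccc(OCc4ccccc4)cc3)Oc12
F7 | step 9 | C4 epimer of oxetane 21 (all-trans) | O1[C@H](c2ccc(OCc3ccccc3)c(OCc3ccccc3)c2)[C@@H](OCc2ccccc2)[C@@H]1c1c(OCc2ccccc2)cc(OCc2ccccc2)c2C[C@H](OCc3ccccc3)[C@@H](c3ccc(OCc4ccccc4)cc3)Oc12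
F8 | step 7 | 3-O-triethylsilyl ether of 13 | CC[Si](CC)(CC)O[C@@H](c1ccc(OCc2ccccc2)c(OCc2ccccc2)c1)[C@@H](OCc1ccccc1)C(=O)N(C)OC
F9 | step 7 | (2R,3S)-2-(benzyloxy)-3-[3,4-bis(benzyloxy)phenyl]-3-(triethylsilyloxy)propanal | CC[Si](CC)(CC)O[C@@H](c1ccc(OCc2ccccc2)c(OCc2ccccc2)c1)[C@@H](OCc1ccccc1)C=O
F10 | step 7 | carbinol from F9 and 14 (both epimers at the new carbinol carbon) | CC[Si](CC)(CC)O[C@@H](c1ccc(OCc2ccccc2)c(OCc2ccccc2)c1)[C@@H](OCc1ccccc1)C(O)c1c(OCc2ccccc2)cc(OCc2ccccc2)c2C[C@H](OCc3ccccc3)[C@@H](c3ccc(OCc4ccccc4)cc3)Oc12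
F11 | step 7 | 3-O-triethylsilyl ether of 17 | CC[Si](CC)(CC)O[C@@H](c1ccc(OCc2ccccc2)c(OCc2ccccc2)c1)[C@@H](OCc1ccccc1)C(=O)c1c(OCc2ccccc2)cc(OCc2ccccc2)c2C[C@H](OCc3ccccc3)[C@@H](c3ccc(OCc4ccccc4)cc3)Oc12
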